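Readings and results were computed with constants of no real substance, noise included.

Answer 5 questions about 4 flasks that share charges and time and differ in temperature.

| setting | south | north-east | winter | dusk | dawn | midnight |
|---|---|---|---|---|---|---|
| Z | 0.25 M | 0.25 M | 0.25 M | 0.25 M | 0.25 M | 0.25 M |
| E | 0.60 equiv | 0.90 equiv | 1.20 equiv | 1.20 equiv | 1.20 equiv | 1.20 equiv |
| temperature | 51 °C | 76 °C | 70 °C | 55 °C | 85 °C | 40 °C |
| remark | run made earlier | run made earlier |  |  |  |  |
| time |  |  | 1.0 h | 1.0 h | 1.0 h | 1.0 h |

| run | time / min | D / % |
|---|---|---|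
| south | 12.0 | 1 |
| south | 25.0 | 0 |
| south | 40.0 | 1 |
| south | 50.0 | 0 |
| south | 60.0 | 2 |
| south | 80.0 | 1 |
| south | 90.0 | 2 |
| north-east | 2.00 | 0 |
| north-east | 6.00 | 0 |
| north-east | 10.0 | 3 |
| north-east | 15.0 | 4 |
| north-east | 20.0 | 16 |
| north-east | 30.0 | 42 |
| north-east | 40.0 | 50 |

(standard deviation of a reading: 1.5 percentage points)

- the numbers in the tables scatter with a standard deviation of 1.5 percentage points
- a reading or a percentage of D counts all its forms, free or not

1. the flask with the highest amount of D, in percent of the Z charged ("all alike" if they lie within 1.5 percentage points) (winter / dusk / dawn / midnight / all alike)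
2. final D, as a percentage of the Z charged, in winter
3. final D, as a percentage of the Z charged, in dusk
4. final D, as a percentage of the Z charged, in dawn
5. final D, as a percentage of the Z charged, in midnight

Read the north-east run first. That flask reads 4 % of D at 15.0 min, then climbs from 16 % at 20.0 min to 42 % at 30.0 min. Take this as autocatalysis, D breeding D. The readings then give 7.18 min as the doubling time, the minutes D needs to double on the climb, a reading for 76 °C and 0.90 equiv, with its scatter.

Now count. From 3 % to 50 % is 4.06 doublings, so the north-east climb takes 29.2 min, about half of the hour.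

Expect Z and E in each flask at the start, with D too low to read. Do not touch a flask that reads low at mid-hour, because a climb of that length is shorter than the time still to run. Expect dawn and winter past the climb by 1.0 h: dawn is hotter than north-east, and winter is cooler but holds more E. Expect midnight still low, since it is colder than south. Dusk is my doubtful flask: 55 °C against south's 51 °C, with twice the E. By my reckoning it ends either before the climb or high, so a few percent is a poor bet.

The forecast differs. It names dawn and gives 50 % for winter, 3 % for dusk, 72 % for dawn and 0.5 % for midnight, and says of dawn: “reaches the ceiling, with some risk of loss”.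

The flasks give 64.5 % in winter, 57.8 % in dusk, 59.2 % in dawn and 1.27 % in midnight, so winter holds the most.

    Z + E + D → 2 D (k = 7.50 M⁻² min⁻¹, Ea = 45.0 kJ mol⁻¹)
    Z + E → D (k = 1.20 × 10⁻⁴ M⁻¹ min⁻¹, Ea = 89.0 kJ mol⁻¹)
    2 Z → Q (k = 0.0570 M⁻¹ min⁻¹, Ea = 64.0 kJ mol⁻¹)
    X ⇌ D, rate k4*(cs4 - [D]) while solid is left; crystals form when [D] > cs4 (solubility = 0.120 M, k = 0.520 min⁻¹)
    (constants at 70 °C)

Dusk parts furthest from the forecast, at 57.8 % against 3 %. Dusk reads 3.76 % of D at 0.500 h and 57.8 % at 1.00 h. That is 3.94 doublings in 30.0 min, so 7.61 min each on average in dusk, against 7.18 min read in north-east. Now take a neighbour of midnight charged with 2.00 equiv of E. It holds 43.4 % of D at 1.00 h against midnight's 1.27 %, which puts it 5.10 doublings ahead at that time; do not turn these into minutes with 7.18 min, a reading at 76 °C and 0.90 equiv. Z left there is 42 %, against 82 % in midnight.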